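Everything rests on cutting the C5=C6 bond of the isoquinoline carbocycle (C4a, C5, C6, C7, C8, C8a). C5 and C6 carry only hydrogen, so this bond can be formed by ring-closing metathesis while C7 and C8 are still tetrahedral. In one operation the metathesis closes the six-membered ring of a pyridyl carbinol that has one vinyl group on C4a and one on C7, giving a 7,8-dihydroisoquinolin-8-ol. The crowded C7–naphthyl bond is never made by biaryl coupling. It is set early as an sp3–sp2 bond, and C7–C8 comes from a gamma-selective allylindium addition. Oxidation at C8 and enolisation finally create the phenol.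

Key step: step 13

Assumption: the target string carries no stereodescriptor, so the C7–naphthyl axis is treated as configurationally undefined and all sp3 intermediates are made as racemates.

**Naphthalene fragment**

Step 1
Reactants: 1 2-bromo-5-methoxybenzaldehyde; 2 dimethyl succinate
Product: 3 (E)-4-(2-bromo-5-methoxyphenyl)-3-(methoxycarbonyl)but-3-enoic acid
Conditions: NaOMe, MeOH, reflux; then aq. HCl
Reagents that add atoms: none
Why: Stobbe condensation, in which the succinate enolate adds to the aldehyde, the aldolate lactonises and base-induced ring opening should give the half-ester with the aryl group cis to the CH2CO2H arm (E alkene), the geometry needed for step 2.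

Step 2
Reactants: 3 (E)-4-(2-bromo-5-methoxyphenyl)-3-(methoxycarbonyl)but-3-enoic acid
Product: 4 methyl 4-acetoxy-8-bromo-5-methoxynaphthalene-2-carboxylate
Conditions: Ac2O, NaOAc, reflux
Reagents that add atoms: acetic anhydride CC(=O)OC(C)=O
Why: Intramolecular Friedel–Crafts acylation of the mixed anhydride, enolisation and acetylation (the naphthol synthesis that classically follows a Stobbe condensation); bromine blocks one ortho position, so the ring can close only at the carbon ortho to the methoxy group.

Step 3
Reactants: 4 methyl 4-acetoxy-8-bromo-5-methoxynaphthalene-2-carboxylate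
Product: 6 methyl 8-bromo-4,5-dimethoxynaphthalene-2-carboxylate, via naphthol 5 (not isolated)
Conditions: K2CO3 (3 equiv), MeOH, rt; then MeI (excess), DMF, 40 °C
Reagents that add atoms: iodomethane CI
Why: Base-catalysed methanolysis of the aryl acetate and Williamson O-methylation of the freed naphtholate in the same flask; the methyl ester can only exchange degenerately with methanol.

Step 4
Reactants: 6 methyl 8-bromo-4,5-dimethoxynaphthalene-2-carboxylate
Product: 7 (8-bromo-4,5-dimethoxynaphthalen-2-yl)methanol
Conditions: i-Bu2AlH (2.5 equiv), CH2Cl2, −78 to 0 °C; aq. potassium sodium tartrate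
Reagents that add atoms: none
Why: Hydride reduction of an aromatic ester to the benzylic alcohol, under which the aryl bromide and the aryl methyl ethers are inert.

Step 5
Reactants: 7 (8-bromo-4,5-dimethoxynaphthalen-2-yl)methanol
Product: 9 1-bromo-4,5-dimethoxy-7-methylnaphthalene, via mesylate 8 (not isolated)
Conditions: MsCl, Et3N, THF, 0 °C; then LiBHEt3 (excess), 0 °C to rt
Reagents that add atoms: methanesulfonyl chloride CS(=O)(=O)Cl (its atoms appear in 8 only, none remain in 9)
Why: Sulfonate activation and SN2 hydride displacement, a standard deoxygenation of a primary benzylic alcohol; at or below room temperature LiBHEt3 should leave the aryl bromide untouched.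

Step 6
Reactants: 9 1-bromo-4,5-dimethoxy-7-methylnaphthalene; 10 acrolein
Product: 12 racemic 1-(4,5-dimethoxy-7-methylnaphthalen-1-yl)prop-2-en-1-ol, via naphthyllithium 11 (not isolated)
Conditions: n-BuLi, THF, −78 °C; then acrolein, −78 °C; aq. NH4Cl
Reagents that add atoms: n-butyllithium [Li]CCCC (lithium appears in 11 only)
Why: Bromine–lithium exchange, faster than ortho-lithiation at −78 °C, and 1,2-addition of the hard aryllithium to acrolein create the future C7–naphthyl bond without steric strain; the carbinol centre forms as a racemate and vanishes in step 7.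

Step 7
Reactants: 12 racemic 1-(4,5-dimethoxy-7-methylnaphthalen-1-yl)prop-2-en-1-ol
Product: 13 (E)-1-(3-bromoprop-1-en-1-yl)-4,5-dimethoxy-7-methylnaphthalene
Conditions: PBr3 (0.4 equiv), Et2O, 0 °C; cold aqueous wash, used crude
Reagents that add atoms: phosphorus tribromide BrP(Br)Br
Why: Bromination with allylic transposition, in which the allyl cation stabilised by the para-methoxy group is captured at its terminus to give the conjugated, thermodynamically preferred E primary bromide; either regioisomeric bromide would in any case lead to the same allylindium reagent.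

**Pyridine fragment**

Step 8
Reactants: 14 2,6-dimethylpyridin-4-ol
Product: 15 3-iodo-2,6-dimethylpyridin-4-ol
Conditions: NIS (1.0 equiv), MeCN, reflux
Reagents that add atoms: N-iodosuccinimide O=C1CCC(=O)N1I
Why: Electrophilic aromatic iodination ortho to the activating 4-oxygen; C3 and C5 are equivalent and one equivalent of reagent limits the reaction to one of them.

Step 9
Reactants: 15 3-iodo-2,6-dimethylpyridin-4-ol
Product: 16 4-chloro-3-iodo-2,6-dimethylpyridine
Conditions: POCl3 (neat), 100 °C; ice, then basify
Reagents that add atoms: phosphoryl chloride O=P(Cl)(Cl)Cl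
Why: Deoxychlorination of a 4-pyridone through its dichlorophosphate by addition–elimination of chloride at C4, which does not touch the C–I bond.

Step 10
Reactants: 16 4-chloro-3-iodo-2,6-dimethylpyridine
Product: 18 4-chloro-2,6-dimethylpyridine-3-carbaldehyde, via pyridylmagnesium chloride 17 (not isolated)
Conditions: i-PrMgCl·LiCl, THF, −30 °C; then DMF, −30 °C to rt; aq. NH4Cl
Reagents that add atoms: N,N-dimethylformamide CN(C)C=O; isopropylmagnesium chloride CC(C)[Mg]Cl (MgCl appears in 17 only)
Why: Iodine–magnesium exchange, selective for C–I over C–Cl, followed by Bouveault-type formylation; the low temperature prevents loss of MgCl2 to a pyridyne, and the Grignard reagent is too weak a kinetic base to metalate the ring methyl groups.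

Step 11
Reactants: 18 4-chloro-2,6-dimethylpyridine-3-carbaldehyde; 19 potassium vinyltrifluoroborate
Product: 20 4-ethenyl-2,6-dimethylpyridine-3-carbaldehyde
Conditions: PdCl2(dppf) (3 mol%), Cs2CO3 (3 equiv), THF–H2O (9:1), 80 °C, trace BHT
Reagents that add atoms: none
Why: Suzuki–Miyaura vinylation; the C4–Cl bond is activated for oxidative addition to zerovalent palladium by the para ring nitrogen and the ortho formyl group, and the radical inhibitor guards the vinylpyridine against polymerisation.

**Union, ring closure and aromatisation**

Step 12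
Reactants: 13 (E)-1-(3-bromoprop-1-en-1-yl)-4,5-dimethoxy-7-methylnaphthalene; 20 4-ethenyl-2,6-dimethylpyridine-3-carbaldehyde
Product: 22 racemic anti (1R*,2S*)-1-(4-ethenyl-2,6-dimethylpyridin-3-yl)-2-(4,5-dimethoxy-7-methylnaphthalen-1-yl)but-3-en-1-ol, via allylindium dibromide 21 (not isolated)
Conditions: In powder, DMF, 0 °C to rt, slow addition of 13 to In and 20; aq. NaHCO3
Reagents that add atoms: indium [In] (present in 21 only)
Why: Barbier-type indium allylation, in which the E allylindium reagent (a sesquibromide, drawn in its simplest form) attacks the aldehyde through its gamma carbon in a Zimmerman–Traxler chair with naphthyl and pyridyl groups equatorial; this forms C7–C8 with the anti relationship, and any syn isomer is carried along because both centres are erased in step 14.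

Step 13
Reactants: 22 racemic anti (1R*,2S*)-1-(4-ethenyl-2,6-dimethylpyridin-3-yl)-2-(4,5-dimethoxy-7-methylnaphthalen-1-yl)but-3-en-1-ol
Product: 23 racemic cis (7S*,8R*)-7-(4,5-dimethoxy-7-methylnaphthalen-1-yl)-1,3-dimethyl-7,8-dihydroisoquinolin-8-ol
Conditions: second-generation Grubbs catalyst RuCl2(H2IMes)(PCy3)(=CHPh) (5 mol%), 1,4-benzoquinone (10 mol%), CH2Cl2 (0.005 M), 40 °C, no acid additive
Reagents that add atoms: none
Why: This is ring-closing olefin metathesis of a styrene-type diene, the reaction type long used to turn 1-(2-vinylaryl)but-3-en-1-ols into 1,2-dihydronaphthalen-1-ols. The benzylidene should exchange first with the aliphatic vinyl group on C7; the new alkylidene then adds [2+2] to the 4-vinyl group, and cycloreversion of the ruthenacyclobutane releases ethene and the C5=C6 bond. The only ring formed is the six-membered carbocycle C4a–C5–C6–C7–C8–C8a, closed by union of the two internal alkene carbons, with the cis alkene geometry imposed by the ring. No stereocentre is created, and C7 and C8 keep their relationship (anti in the chain, cis in the ring), which is irrelevant later. Cyclisation must outrun cross-metathesis, catalyst binding and alkene migration: two monosubstituted alkenes held close by the ortho-disubstituted pyridine and high dilution favour the ring, the nitrogen lies between two methyl groups and is a poor ligand for ruthenium, and benzoquinone intercepts ruthenium hydrides that would move the C7 vinyl group into conjugation with the naphthalene. Acid is left out on purpose, since a protonated 4-vinylpyridine would invite conjugate addition of the C8 hydroxyl and the product is only one dehydration away from an 8-deoxy isoquinoline.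

Step 14
Reactants: 23 racemic cis (7S*,8R*)-7-(4,5-dimethoxy-7-methylnaphthalen-1-yl)-1,3-dimethyl-7,8-dihydroisoquinolin-8-ol
Product: 25 dioncophylleine D, via 7H-isoquinolin-8-one 24 (not isolated)
Conditions: Dess–Martin periodinane (1.1 equiv), NaHCO3, CH2Cl2, 0 °C to rt
Reagents that add atoms: none
Why: Dess–Martin oxidation of a secondary benzylic-type carbinol gives a ketone whose C7–H is flanked by carbonyl, alkene and aryl groups, so it should enolise at once because this completes the aromatic sextet and erases both stereocentres; NaHCO3 takes up the acetic acid so that oxidation and not dehydration occurs.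

**Compound list**

1 | 2-bromo-5-methoxybenzaldehyde | COc1ccc(Br)c(C=O)c1 | starting material
2 | dimethyl succinate | COC(=O)CCC(=O)OC | starting material
3 | (E)-4-(2-bromo-5-methoxyphenyl)-3-(methoxycarbonyl)but-3-enoic acid | COC(=O)/C(CC(=O)O)=C/c1cc(OC)ccc1Br | intermediate
4 | methyl 4-acetoxy-8-bromo-5-methoxynaphthalene-2-carboxylate | COC(=O)c1cc(OC(C)=O)c2c(OC)ccc(Br)c2c1 | intermediate
5 | methyl 8-bromo-4-hydroxy-5-methoxynaphthalene-2-carboxylate (not isolated) | COC(=O)c1cc(O)c2c(OC)ccc(Br)c2c1 | intermediate
6 | methyl 8-bromo-4,5-dimethoxynaphthalene-2-carboxylate | COC(=O)c1cc(OC)c2c(OC)ccc(Br)c2c1 | intermediate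
7 | (8-bromo-4,5-dimethoxynaphthalen-2-yl)methanol | OCc1cc(OC)c2c(OC)ccc(Br)c2c1 | intermediate
8 | (8-bromo-4,5-dimethoxynaphthalen-2-yl)methyl methanesulfonate (not isolated) | CS(=O)(=O)OCc1cc(OC)c2c(OC)ccc(Br)c2c1 | intermediate
9 | 1-bromo-4,5-dimethoxy-7-methylnaphthalene | COc1ccc(Br)c2cc(C)cc(OC)c12 | intermediate
10 | acrolein | C=CC=O | starting material
11 | (4,5-dimethoxy-7-methylnaphthalen-1-yl)lithium (not isolated) | [Li]c1ccc(OC)c2c(OC)cc(C)cc12 | intermediate
12 | racemic 1-(4,5-dimethoxy-7-methylnaphthalen-1-yl)prop-2-en-1-ol (S enantiomer drawn) | C=C[C@H](O)c1ccc(OC)c2c(OC)cc(C)cc12 | intermediate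
13 | (E)-1-(3-bromoprop-1-en-1-yl)-4,5-dimethoxy-7-methylnaphthalene | COc1ccc(/C=C/CBr)c2cc(C)cc(OC)c12 | intermediate
14 | 2,6-dimethylpyridin-4-ol | Cc1cc(O)cc(C)n1 | starting material
15 | 3-iodo-2,6-dimethylpyridin-4-ol | Cc1cc(O)c(I)c(C)n1 | intermediate
16 | 4-chloro-3-iodo-2,6-dimethylpyridine | Cc1cc(Cl)c(I)c(C)n1 | intermediate
17 | (4-chloro-2,6-dimethylpyridin-3-yl)magnesium chloride (not isolated) | Cc1cc(Cl)c([Mg]Cl)c(C)n1 | intermediate
18 | 4-chloro-2,6-dimethylpyridine-3-carbaldehyde | Cc1cc(Cl)c(C=O)c(C)n1 | intermediate
19 | potassium vinyltrifluoroborate | [K+].C=C[B-](F)(F)F | starting material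
20 | 4-ethenyl-2,6-dimethylpyridine-3-carbaldehyde | C=Cc1cc(C)nc(C)c1C=O | intermediate
21 | (E)-3-(4,5-dimethoxy-7-methylnaphthalen-1-yl)prop-2-enylindium dibromide, simplest form of the sesquibromide (not isolated) | COc1ccc(/C=C/C[In](Br)Br)c2cc(C)cc(OC)c12 | intermediate
22 | racemic anti 1-(4-ethenyl-2,6-dimethylpyridin-3-yl)-2-(4,5-dimethoxy-7-methylnaphthalen-1-yl)but-3-en-1-ol (1R,2S enantiomer drawn) | C=Cc1cc(C)nc(C)c1[C@H](O)[C@@H](C=C)c1ccc(OC)c2c(OC)cc(C)cc12 | intermediate
23 | racemic cis 7-(4,5-dimethoxy-7-methylnaphthalen-1-yl)-1,3-dimethyl-7,8-dihydroisoquinolin-8-ol (7S,8R enantiomer drawn) | Cc1cc2C=C[C@@H](c3ccc(OC)c4c(OC)cc(C)cc34)[C@@H](O)c2c(C)n1 | intermediate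
24 | racemic 7-(4,5-dimethoxy-7-methylnaphthalen-1-yl)-1,3-dimethylisoquinolin-8(7H)-one (7S enantiomer drawn; not isolated) | Cc1cc2C=C[C@@H](c3ccc(OC)c4c(OC)cc(C)cc34)C(=O)c2c(C)n1 | intermediate
25 | dioncophylleine D, 7-(4,5-dimethoxy-7-methylnaphthalen-1-yl)-1,3-dimethylisoquinolin-8-ol | COc1ccc(-c2ccc3cc(C)nc(C)c3c2O)c2cc(C)cc(OC)c12 | target

Total step count: 14. Longest linear sequence: 10 (steps 1 to 7, then 12, 13 and 14).

**Steps most likely to fail**

**Step 13.**
- What may go wrong:
  - binding of the pyridine nitrogen to ruthenium, or base-induced decay of the catalyst;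
  - hydride-mediated migration of the C7 vinyl double bond into conjugation with the naphthalene;
  - intermolecular metathesis;
  - loss of water from the product on prolonged heating.
- The fallback sets out from 18 and 13 and returns at 25. It closes the ring at C4a–C5 by an intramolecular B-alkyl Suzuki–Miyaura coupling.
- Indium-mediated addition of 13 to the chloro aldehyde 18 (In, DMF) should give racemic anti 1-(4-chloro-2,6-dimethylpyridin-3-yl)-2-(4,5-dimethoxy-7-methylnaphthalen-1-yl)but-3-en-1-ol F1.
- Hydroboration with 9-BBN-H (2.2 equiv, THF) places boron on the terminal carbon and takes up the carbinol as its borinate, giving the bis(9-BBN) adduct F2.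
- This adduct is not isolated. It is heated with PdCl2(dppf) and Cs2CO3 in DMF–H2O at 70 °C to give racemic cis 7-(4,5-dimethoxy-7-methylnaphthalen-1-yl)-1,3-dimethyl-5,6,7,8-tetrahydroisoquinolin-8-ol F3.
- Dess–Martin oxidation leads to racemic 7-(4,5-dimethoxy-7-methylnaphthalen-1-yl)-1,3-dimethyl-6,7-dihydroisoquinolin-8(5H)-one F4.
- Dehydrogenation over Pd/C in refluxing mesitylene, the classical tetralone-to-naphthol aromatisation, gives 25.

**Step 12.**
- What may go wrong:
  - sluggish addition to the doubly ortho-substituted aldehyde, which leaves time for reductive homocoupling and solvolysis of the labile bromide;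
  - erosion of gamma selectivity through reversible addition.
- The fallback sets out from 12 and 20 and returns at 22. It replaces the Barbier reaction with a thermal allylboration and also bypasses bromide 13.
- Palladium-catalysed borylation of the allylic alcohol 12 (B2pin2, Pd(MeCN)4(BF4)2, DMSO–MeOH, rt) should give the linear (E)-2-[3-(4,5-dimethoxy-7-methylnaphthalen-1-yl)prop-2-en-1-yl]-4,4,5,5-tetramethyl-1,3,2-dioxaborolane F5.
- This boronate is a storable reagent. Heated with 20 in toluene, it adds through a closed chair transition state exclusively at its gamma carbon, and after aqueous work-up gives the same anti carbinol 22.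

**Step 14.**
- What may go wrong:
  - elimination of water to the 8-deoxy isoquinoline, competing with oxidation at the hindered C8, which lies peri to the C1 methyl group;
  - further oxidation of the electron-rich phenol by surplus periodinane.
- The fallback sets out from 22 and returns at 24. It reverses the order of oxidation and ring closure.
- Buffered Dess–Martin oxidation of the open-chain carbinol 22, which cannot aromatise by dehydration, should give racemic 1-(4-ethenyl-2,6-dimethylpyridin-3-yl)-2-(4,5-dimethoxy-7-methylnaphthalen-1-yl)but-3-en-1-one F6.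
- F6 is submitted at once to RuCl2(H2IMes)(PCy3)(=CHPh) and 1,4-benzoquinone in dilute CH2Cl2, before its double bond can move into conjugation.
- Ring closure then delivers ketone 24 directly, and 24 enolises to 25 with no oxidant present.

Further compounds
F1 | step 13 | racemic anti 1-(4-chloro-2,6-dimethylpyridin-3-yl)-2-(4,5-dimethoxy-7-methylnaphthalen-1-yl)but-3-en-1-ol (1R,2S drawn) | Clc1cc(C)nc(C)c1[C@H](O)[C@@H](C=C)c1ccc(OC)c2c(OC)cc(C)cc12
F2 | step 13 | bis(9-BBN) adduct of F1, boron on the terminal carbon and on the carbinol oxygen (not isolated) | Clc1cc(C)nc(C)c1[C@H](OB1C2CCCC1CCC2)[C@@H](CCB1C2CCCC1CCC2)c1ccc(OC)c2c(OC)cc(C)cc12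
F3 | step 13 | racemic cis 7-(4,5-dimethoxy-7-methylnaphthalen-1-yl)-1,3-dimethyl-5,6,7,8-tetrahydroisoquinolin-8-ol (7S,8R drawn) | Cc1cc2CC[C@@H](c3ccc(OC)c4c(OC)cc(C)cc34)[C@@H](O)c2c(C)n1
F4 | step 13 | racemic 7-(4,5-dimethoxy-7-methylnaphthalen-1-yl)-1,3-dimethyl-6,7-dihydroisoquinolin-8(5H)-one (7S drawn) | Cc1cc2CC[C@@H](c3ccc(OC)c4c(OC)cc(C)cc34)C(=O)c2c(C)n1
F5 | step 12 | (E)-2-[3-(4,5-dimethoxy-7-methylnaphthalen-1-yl)prop-2-en-1-yl]-4,4,5,5-tetramethyl-1,3,2-dioxaborolane | COc1ccc(/C=C/CB2OC(C)(C)C(C)(C)O2)c2cc(C)cc(OC)c12
F6 | step 14 | racemic 1-(4-ethenyl-2,6-dimethylpyridin-3-yl)-2-(4,5-dimethoxy-7-methylnaphthalen-1-yl)but-3-en-1-one (2S drawn) | C=Cc1cc(C)nc(C)c1C(=O)[C@@H](C=C)c1ccc(OC)c2c(OC)cc(C)cc12
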